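Ring A (C5–C10) is treated as a dearomatised 4-methylcatechol: C5 carries a methyl group and sits para to the C8 oxygen, while C9 carries the second oxygen. The route therefore rests on the C4–C5 bond, formed when the para carbon C5 of a C8 phenoxide adds to the β-carbon C4 of an (E)-enone tethered to C10 through C1–C3. One operation closes ring B, creates the quaternary C5 and the C4 stereocentre with the methyls cis, and leaves the C2 ketone, a C8 dienone carbonyl and a C9 enol ether as the later diol. The precursor is (E)-1-[3-hydroxy-2-(methoxymethoxy)-6-methylphenyl]pent-3-en-2-one.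

Key step: step 9

Remark: locants follow the target (ring B C10–C1–C2(=O)–C3–C4–C5, ring A C5–C6–C7–C8–C9–C10, C11–C13 = isopropenyl) and α is the face of the C5 methyl; O9 is carried as a MOM ether instead of a methyl ether so that it can be freed once C9 is saturated; the C2 carbinol/epoxide centre in 6, 7, 8 and 10 is racemic and is erased on oxidation.

Step 1
Reactants: 1 2-hydroxy-4-methylbenzaldehyde; 2 allyl bromide
Product: 3 2-(allyloxy)-4-methylbenzaldehyde
Conditions: K2CO3, DMF, 50 °C
Reagents that add atoms: allyl bromide, C=CCBr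
Why: Williamson ether synthesis on the phenoxide puts the allyl group on the oxygen that becomes O9 (meta to the ring methyl).

Step 2
Reactants: 3 2-(allyloxy)-4-methylbenzaldehyde
Product: 4 3-allyl-2-hydroxy-4-methylbenzaldehyde
Conditions: N,N-diethylaniline, 200 °C
Reagents that add atoms: none
Why: The aromatic Claisen rearrangement ([3,3] shift, then tautomerisation) has only one free ortho carbon available, so the allyl chain lands on the future C10 between O9 and the methyl-bearing C5.

Step 3
Reactants: 4 3-allyl-2-hydroxy-4-methylbenzaldehyde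
Product: 5 3-allyl-2-(methoxymethoxy)-4-methylbenzaldehyde
Conditions: MOMCl, i-Pr2NEt, CH2Cl2, 0 °C → rt
Reagents that add atoms: chloromethyl methyl ether, COCCl
Why: Base-mediated O-alkylation gives an acetal-type ether that tolerates peracid, organometallics, base and hydrogenation and, unlike a methyl ether, can later be removed from a saturated C9 by mild acid.

Step 4
Reactants: 5 3-allyl-2-(methoxymethoxy)-4-methylbenzaldehyde
Product: 7 2-(methoxymethoxy)-4-methyl-3-(oxiran-2-ylmethyl)phenol (racemic), via epoxy aryl formate 6 (not isolated)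
Conditions: mCPBA (2.5 equiv), CH2Cl2, 0 °C → rt; then K2CO3 (cat.), MeOH, rt
Reagents that add atoms: mCPBA, OOC(=O)c1cccc(Cl)c1
Why: Baeyer–Villiger (Dakin-type) oxidation of the electron-rich o-alkoxybenzaldehyde with aryl migration turns the formyl carbon into the formate of the O8 phenol while the same peracid epoxidises the allyl alkene (Prilezhaev), and methanolysis then frees the phenol; the epoxide carbon forms racemic and is erased in step 7.

Step 5
Reactants: 7 2-(methoxymethoxy)-4-methyl-3-(oxiran-2-ylmethyl)phenol
Product: 8 tert-butyldimethyl{[2-(methoxymethoxy)-4-methyl-3-(oxiran-2-ylmethyl)phenyl]oxy}silane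
Conditions: TBSCl, imidazole, DMF, rt
Reagents that add atoms: tert-butyldimethylsilyl chloride, CC(C)(C)[Si](C)(C)Cl
Why: Imidazole-promoted silylation protects the O8 phenol only after O9 is capped, so no silyl migration between the two catechol oxygens is possible.

Step 6
Reactants: 8 silyl-protected epoxide; 9 vinylmagnesium bromide
Product: 10 1-{3-[(tert-butyldimethylsilyl)oxy]-2-(methoxymethoxy)-6-methylphenyl}pent-4-en-2-ol (racemic)
Conditions: CuI (10 mol %), THF, −30 → 0 °C; aq. NH4Cl
Reagents that add atoms: vinylmagnesium bromide, C=C[Mg]Br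
Why: Copper-catalysed SN2 opening of the terminal epoxide at its unsubstituted carbon (C3) adds C4 and the carbon of the future C4 methyl group.

Step 7
Reactants: 10 homoallylic alcohol
Product: 12 (E)-1-{3-[(tert-butyldimethylsilyl)oxy]-2-(methoxymethoxy)-6-methylphenyl}pent-3-en-2-one, via allyl ketone 11 (not isolated)
Conditions: Dess–Martin periodinane, CH2Cl2, rt; NaHCO3 wash; then DBU (0.2 equiv), CH2Cl2, rt
Reagents that add atoms: none
Why: Dess–Martin oxidation gives the C2 ketone and amidine-base prototropy then moves the β,γ double bond into conjugation, giving the thermodynamically favoured (E)-enone.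

Step 8
Reactants: 12 (E)-enone silyl ether
Product: 13 (E)-1-[3-hydroxy-2-(methoxymethoxy)-6-methylphenyl]pent-3-en-2-one
Conditions: TBAF, AcOH (1:1), THF, 0 °C
Reagents that add atoms: none
Why: Fluoride cleavage of the aryl silyl ether under acetic acid buffering frees the phenol without forming free phenoxide, so no uncatalysed ring closure can start.

Step 9
Reactants: 13 (E)-1-[3-hydroxy-2-(methoxymethoxy)-6-methylphenyl]pent-3-en-2-one
Product: 14 (4S,4aS)-8-(methoxymethoxy)-4,4a-dimethyl-3,4-dihydronaphthalene-2,7(1H,4aH)-dione (route locants: 4α,5α-dimethyl; C2 ketone; C6=C7; C8 ketone; C9(OMOM)=C10)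
Conditions: chiral bifunctional phase-transfer catalyst (N-benzylcinchoninium or N-benzylcinchonidinium type with free hydroxyl, 10 mol %; the pseudoenantiomer that a first screen shows to furnish the drawn configuration), Cs2CO3 (1.5 equiv), toluene, −20 °C; AcOH quench at −20 °C
Reagents that add atoms: none
Why: Proposed new method: the phenoxide of 13 is an ambident nucleophile whose para carbon C5 adds to the enone β-carbon C4, the arene becoming the C8 dienone, and the C2 enolate then relays its charge to the more acidic C1 position, so that the adduct is held as a vinylogous 1,3-diketonate that cannot undergo retro-Michael re-aromatisation before the acidic quench. The closest known reaction types are catalytic asymmetric alkylative dearomatisations of phenols and naphthols under chiral ion-pair or bifunctional base catalysis and the classical intramolecular para-alkylation of phenoxides by tethered electrophiles. Ring B closes in a 6-endo-trig mode through the three-atom tether C1–C2–C3 on C10. C4 is set relative to C5 by a chair-like transition state in which the (E)-enone holds its methyl pseudo-equatorial, which translates directly into the cis relation of the C4 and C5 methyls. The absolute sense, that is the arene face alkylated at C5, is imposed by the chiral cation, which ion-pairs with the C8 phenoxide and hydrogen-bonds to the C2 carbonyl. The step needs C- over O-alkylation and para over ortho attack, and the substrate secures both because O8 and C7 cannot reach C4 through the meta tether and C9 is blocked by its protected oxygen.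

Step 10
Reactants: 14 bicyclic dienone
Product: 15 9β-(methoxymethoxy)-4α,5α-dimethyl-10αH-decalin-2,8-dione (cis-fused)
Conditions: H2 (5 bar), 10% Pd/C, EtOAc–pyridine, rt
Reagents that add atoms: none
Why: Heterogeneous syn-hydrogenation first saturates C6=C7 and then delivers both hydrogens to the tetrasubstituted enol-ether bond C9=C10 from the α face, as in the cis-selective Pd hydrogenation of angularly methylated Δ1(9)-2-octalones and Δ4-3-keto steroids in basic medium, so that C10–H and C9–H end α (cis ring fusion, O9 β).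

Step 11
Reactants: 15 cis-fused diketone
Product: 17 2α-methoxy-2β,9β-epoxy-4α,5α-dimethyl-10αH-decalin-8-one (bridged methyl ketal), via 9β-hydroxy diketone 16 (not isolated)
Conditions: HCl (cat.), MeOH, 40 °C
Reagents that add atoms: methanol, CO
Why: Acid-catalysed acetal exchange removes the MOM group and the freed 9β-hydroxyl, which on the cis-fused skeleton stands 1,3-diaxial to C2, closes a five-membered mixed methyl ketal (intramolecular ketalisation) whose geometry fixes the new C2 centre (bridging oxygen β, methoxy α), protects C2 and O9 together and locks the bicycle in one folded conformation that only the 9β-oxy-10α-H isomer can reach.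

Step 12
Reactants: 17 bridged ketal ketone; 18 acetone
Product: 19 7α-(2-hydroxypropan-2-yl)-2α-methoxy-2β,9β-epoxy-4α,5α-dimethyl-10αH-decalin-8-one
Conditions: LDA, THF, −78 °C; ZnCl2; acetone, −78 → −40 °C; aq. NH4Cl
Reagents that add atoms: acetone, CC(C)=O
Why: Kinetic deprotonation occurs at C7 (the C9–H is equatorial and stereoelectronically inert) and the zinc enolate adds to acetone (directed aldol) on the convex α face, the β face being the concave side screened by the C5–C4 bond and the bridging oxygen, which places the side chain 7α-equatorial, also the thermodynamic epimer.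

Step 13
Reactants: 19 aldol adduct
Product: 20 7α-(2-hydroxypropan-2-yl)-2α-methoxy-2β,9β-epoxy-4α,5α-dimethyl-10αH-decalin-8β-ol
Conditions: NaBH4, CeCl3·7H2O, MeOH, −40 °C
Reagents that add atoms: none
Why: Luche-type borohydride reduction attacks the C8 carbonyl axially from the open convex α face, anti to the axial C9–O bond (Felkin–Anh), and gives the equatorial 8β-alcohol, trans to the C7 side chain and cis to O9.

Step 14
Reactants: 20 bridged ketal diol
Product: 21 8β,9β-dihydroxy-7α-(2-hydroxypropan-2-yl)-4α,5α-dimethyl-10αH-decalin-2-one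
Conditions: 0.5 M HCl, THF–H2O, rt
Reagents that add atoms: water, O
Why: Aqueous acid hydrolysis of the mixed ketal returns the C2 ketone and the free 9β-hydroxyl under conditions that leave the tertiary alcohol and all stereocentres untouched.

Step 15
Reactants: 21 keto triol; 22 (R)-2-methylbutanoic acid
Product: 23 8β,9β-bis{[(R)-2-methylbutanoyl]oxy}-7α-(2-hydroxypropan-2-yl)-4α,5α-dimethyl-10αH-decalin-2-one
Conditions: 22 (3 equiv), EDC·HCl, DMAP, CH2Cl2, rt → 40 °C
Reagents that add atoms: (R)-2-methylbutanoic acid, CC[C@@H](C)C(=O)O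
Why: Carbodiimide/DMAP (Steglich) esterification acylates the two secondary hydroxyls while the tertiary C11 hydroxyl stays inert, and any 8→9 acyl migration is without consequence because both acyl groups are identical.

Step 16
Reactants: 23 diester tertiary alcohol
Product: 24 target, (4S,5R,7R,8R,9S,10S)-8β,9β-bis{[(R)-2-methylbutanoyl]oxy}-7α-isopropenyl-4α,5α-dimethyl-10αH-decalin-2-one
Conditions: SOCl2, pyridine, CH2Cl2, −30 → 0 °C
Reagents that add atoms: none
Why: E2-type dehydration of the tertiary alcohol through its chlorosulfite with pyridine should remove one of the six methyl hydrogens in preference to the single hindered C7–H flanked by the C8 ester, giving the isopropenyl group without touching any stereocentre.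

Compound list
1 | 2-hydroxy-4-methylbenzaldehyde | O=Cc1ccc(C)cc1O | starting material
2 | allyl bromide | C=CCBr | starting material
3 | 2-(allyloxy)-4-methylbenzaldehyde | O=Cc1ccc(C)cc1OCC=C | intermediate
4 | 3-allyl-2-hydroxy-4-methylbenzaldehyde | O=Cc1ccc(C)c(CC=C)c1O | intermediate
5 | 3-allyl-2-(methoxymethoxy)-4-methylbenzaldehyde | O=Cc1ccc(C)c(CC=C)c1OCOC | intermediate
6 | 2-(methoxymethoxy)-4-methyl-3-(oxiran-2-ylmethyl)phenyl formate (racemic) | O=COc1ccc(C)c(CC2CO2)c1OCOC | intermediate (not isolated)
7 | 2-(methoxymethoxy)-4-methyl-3-(oxiran-2-ylmethyl)phenol (racemic) | Oc1ccc(C)c(CC2CO2)c1OCOC | intermediate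
8 | tert-butyldimethyl{[2-(methoxymethoxy)-4-methyl-3-(oxiran-2-ylmethyl)phenyl]oxy}silane (racemic) | CC(C)(C)[Si](C)(C)Oc1ccc(C)c(CC2CO2)c1OCOC | intermediate
9 | vinylmagnesium bromide | C=C[Mg]Br | starting material
10 | 1-{3-[(tert-butyldimethylsilyl)oxy]-2-(methoxymethoxy)-6-methylphenyl}pent-4-en-2-ol (racemic) | C=CCC(O)Cc1c(C)ccc(O[Si](C)(C)C(C)(C)C)c1OCOC | intermediate
11 | 1-{3-[(tert-butyldimethylsilyl)oxy]-2-(methoxymethoxy)-6-methylphenyl}pent-4-en-2-one | C=CCC(=O)Cc1c(C)ccc(O[Si](C)(C)C(C)(C)C)c1OCOC | intermediate (not isolated)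
12 | (E)-1-{3-[(tert-butyldimethylsilyl)oxy]-2-(methoxymethoxy)-6-methylphenyl}pent-3-en-2-one | C/C=C/C(=O)Cc1c(C)ccc(O[Si](C)(C)C(C)(C)C)c1OCOC | intermediate
13 | (E)-1-[3-hydroxy-2-(methoxymethoxy)-6-methylphenyl]pent-3-en-2-one | C/C=C/C(=O)Cc1c(C)ccc(O)c1OCOC | intermediate (key-step precursor)
14 | (4S,4aS)-8-(methoxymethoxy)-4,4a-dimethyl-3,4-dihydronaphthalene-2,7(1H,4aH)-dione | C[C@H]1CC(=O)CC2=C(OCOC)C(=O)C=C[C@]12C | intermediate (key-step product)
15 | 9β-(methoxymethoxy)-4α,5α-dimethyl-10αH-decalin-2,8-dione | O=C1CC[C@@]2(C)[C@H](CC(=O)C[C@@H]2C)[C@@H]1OCOC | intermediate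
16 | 9β-hydroxy-4α,5α-dimethyl-10αH-decalin-2,8-dione | O=C1CC[C@@]2(C)[C@H](CC(=O)C[C@@H]2C)[C@@H]1O | intermediate (not isolated)
17 | 2α-methoxy-2β,9β-epoxy-4α,5α-dimethyl-10αH-decalin-8-one | O=C1CC[C@@]2(C)[C@@H]3C[C@](OC)(C[C@@H]2C)O[C@H]13 | intermediate
18 | acetone | CC(C)=O | starting material
19 | 7α-(2-hydroxypropan-2-yl)-2α-methoxy-2β,9β-epoxy-4α,5α-dimethyl-10αH-decalin-8-one | O=C1[C@@H](C(C)(C)O)C[C@@]2(C)[C@@H]3C[C@](OC)(C[C@@H]2C)O[C@H]13 | intermediate
20 | 7α-(2-hydroxypropan-2-yl)-2α-methoxy-2β,9β-epoxy-4α,5α-dimethyl-10αH-decalin-8β-ol | O[C@@H]1[C@@H](C(C)(C)O)C[C@@]2(C)[C@@H]3C[C@](OC)(C[C@@H]2C)O[C@H]13 | intermediate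
21 | 8β,9β-dihydroxy-7α-(2-hydroxypropan-2-yl)-4α,5α-dimethyl-10αH-decalin-2-one | O[C@@H]1[C@@H](C(C)(C)O)C[C@@]2(C)[C@H](CC(=O)C[C@@H]2C)[C@@H]1O | intermediate
22 | (R)-2-methylbutanoic acid | CC[C@@H](C)C(=O)O | starting material
23 | 8β,9β-bis{[(R)-2-methylbutanoyl]oxy}-7α-(2-hydroxypropan-2-yl)-4α,5α-dimethyl-10αH-decalin-2-one | CC[C@@H](C)C(=O)O[C@@H]1[C@@H](C(C)(C)O)C[C@@]2(C)[C@H](CC(=O)C[C@@H]2C)[C@@H]1OC(=O)[C@H](C)CC | intermediate
24 | (4S,5R,7R,8R,9S,10S)-8β,9β-bis{[(R)-2-methylbutanoyl]oxy}-7α-isopropenyl-4α,5α-dimethyl-10αH-decalin-2-one (CNP0248369.1) | C=C(C)[C@H]1C[C@@]2(C)[C@H](CC(=O)C[C@@H]2C)[C@H](OC(=O)[C@H](C)CC)[C@@H]1OC(=O)[C@H](C)CC | target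

Total step count: 16. Longest linear sequence: 16 steps (1 → 24).

Steps most likely to fail

Step 9 (proposed new method). The phenoxide may not add at a useful rate, the adduct may revert by retro-Michael re-aromatisation before it is held as the C1 enolate, or the catalyst may discriminate the two arene faces poorly. The fallback forms the same C4–C5 bond by the long-known intramolecular para-alkylation of a phenoxide by a tethered sulfonate, with C4 taken from the chiral pool; it sets out from 8 and comes back at 14. Periodic acid cleaves the epoxide of 8 to the arylacetaldehyde F1, and propane-1,3-dithiol with catalytic iodine converts it into the 2-benzyl-1,3-dithiane F2. Lithiation with n-BuLi and opening of (R)-propylene oxide at its CH2 carbon gives the (R)-carbinol F3, which MsCl/Et3N turns into the mesylate F4. Buffered TBAF frees the phenol F5, and KOt-Bu in t-BuOH–THF closes ring B by SN2 attack of C5 on C4 with inversion (chair-like closure, C4 methyl equatorial, hence cis to the C5 methyl) to the dithiane-masked dienone F6. MeI/CaCO3 in aqueous MeCN then unmasks the C2 ketone to give 14.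

Step 10. The tetrasubstituted enol-ether bond may resist hydrogenation, or hydrogen may be taken up from the β face and lead into the trans-fused series. The fallback replaces steric control by hydroxyl direction; it sets out from 14 and comes back at 15. Wilkinson's catalyst saturates only C6=C7 to give the enone dione F7. NaBH4/CeCl3 reduces both ketones to the diol F8, whose allylic C8 hydroxyl is α (hydride anti to the axial C5 methyl, as for Δ4-3-keto steroids) and whose C2 carbinol is mainly equatorial and of no consequence. Crabtree's catalyst, bound to the 8α-hydroxyl, then delivers hydrogen to the α face of C9=C10 to give the saturated diol F9. Dess–Martin oxidation of both carbinols returns 15.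

Step 16. The elimination may lose regiocontrol (abstraction of the C7 hydrogen to the tetrasubstituted isopropylidene isomer) or the tertiary centre may ionise with participation of the neighbouring ester. The fallback avoids any dehydration by introducing the intact isopropenyl group; it sets out from 17 and comes back at 24. Palladium-catalysed α-alkenylation of the enolate of 17 with 2-bromopropene (LiHMDS, Pd2(dba)3, P(t-Bu)3) gives the 7α-isopropenyl ketone F10, with convex-face, equatorial C7 as before. Immediate NaBH4/CeCl3 reduction, before the β,γ-alkene can move into conjugation, gives the 8β-alcohol F11. Dilute aqueous acid opens the bridged ketal to the diol ketone F12, and the esterification conditions of step 15 convert it into 24.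

Further compounds
F1 | step 9 | 2-{3-[(tert-butyldimethylsilyl)oxy]-2-(methoxymethoxy)-6-methylphenyl}acetaldehyde | O=CCc1c(C)ccc(O[Si](C)(C)C(C)(C)C)c1OCOC
F2 | step 9 | 2-{3-[(tert-butyldimethylsilyl)oxy]-2-(methoxymethoxy)-6-methylbenzyl}-1,3-dithiane | C1CSC(Cc2c(C)ccc(O[Si](C)(C)C(C)(C)C)c2OCOC)SC1
F3 | step 9 | (R)-1-(2-{3-[(tert-butyldimethylsilyl)oxy]-2-(methoxymethoxy)-6-methylbenzyl}-1,3-dithian-2-yl)propan-2-ol | C[C@@H](O)CC1(Cc2c(C)ccc(O[Si](C)(C)C(C)(C)C)c2OCOC)SCCCS1
F4 | step 9 | (R)-1-(2-{3-[(tert-butyldimethylsilyl)oxy]-2-(methoxymethoxy)-6-methylbenzyl}-1,3-dithian-2-yl)propan-2-yl methanesulfonate | C[C@@H](OS(C)(=O)=O)CC1(Cc2c(C)ccc(O[Si](C)(C)C(C)(C)C)c2OCOC)SCCCS1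
F5 | step 9 | (R)-1-{2-[3-hydroxy-2-(methoxymethoxy)-6-methylbenzyl]-1,3-dithian-2-yl}propan-2-yl methanesulfonate | C[C@@H](OS(C)(=O)=O)CC1(Cc2c(C)ccc(O)c2OCOC)SCCCS1
F6 | step 9 | 1,3-dithiane (at C2) of dienone 14 | C[C@H]1CC2(SCCCS2)CC3=C(OCOC)C(=O)C=C[C@]13C
F7 | step 10 | 6,7-dihydro derivative of 14 (9-(methoxymethoxy)-4α,5α-dimethyl-Δ9(10)-octalin-2,8-dione) | C[C@H]1CC(=O)CC2=C(OCOC)C(=O)CC[C@]12C
F8 | step 10 | 9-(methoxymethoxy)-4α,5α-dimethyl-Δ9(10)-octalin-2,8α-diol (C2 epimers) | C[C@H]1CC(O)CC2=C(OCOC)[C@@H](O)CC[C@]12C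
F9 | step 10 | 9β-(methoxymethoxy)-4α,5α-dimethyl-10αH-decalin-2,8α-diol (C2 epimers) | O[C@H]1CC[C@@]2(C)[C@H](CC(O)C[C@@H]2C)[C@@H]1OCOC
F10 | step 16 | 7α-isopropenyl-2α-methoxy-2β,9β-epoxy-4α,5α-dimethyl-10αH-decalin-8-one | O=C1[C@@H](C(C)=C)C[C@@]2(C)[C@@H]3C[C@](OC)(C[C@@H]2C)O[C@H]13
F11 | step 16 | 7α-isopropenyl-2α-methoxy-2β,9β-epoxy-4α,5α-dimethyl-10αH-decalin-8β-ol | O[C@@H]1[C@@H](C(C)=C)C[C@@]2(C)[C@@H]3C[C@](OC)(C[C@@H]2C)O[C@H]13
F12 | step 16 | 8β,9β-dihydroxy-7α-isopropenyl-4α,5α-dimethyl-10αH-decalin-2-one | O[C@@H]1[C@@H](C(C)=C)C[C@@]2(C)[C@H](CC(=O)C[C@@H]2C)[C@@H]1O
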